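**Plan**
- Retrosynthesis: after removal of two benzyl ethers, the only skeletal cut is the depside bond, taken on the phenol side between the ester oxygen and C4' of ring B (the methyl 2-hydroxy-3,6-dimethylbenzoate ring, C1' bearing CO2Me).
- Enabling feature: the acyl carbon on C1 of ring A lies between the C2 oxygen and the C6 propyl and resists attack, whereas C4' of ring B has only the C3' methyl on one side and H at C5' on the other. The carboxylate oxygen is therefore arylated at C4'.
- Forward: ring A acid 6 comes from 5-propylresorcinol (formylation, 4-O-methylation, 2-O-benzylation, oxidation). Ring B boronic acid 11 comes from atraric acid (4-O-triflation, 2-O-benzylation, borylation, boronate cleavage). Both benzene rings are bought, so no ring is formed.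
- The two halves are joined by copper-mediated oxidative O-arylation, and hydrogenolysis of both benzyl ethers ends the route.
- Stereochemistry: the target has no stereocentre and no stereogenic double bond, so nothing has to be controlled.

Key step: step 9

Remark: 5-propylresorcinol and atraric acid are taken as purchasable. In step 9 Cu(OTf)2 is used substoichiometrically with air as terminal oxidant, so the coupling is balanced as acid + boronic acid + ½ O2 → ester + boric acid.

**Step 1**
Reactants: 1 5-propylresorcinol
Product: 3 2,4-dihydroxy-6-propylbenzaldehyde, via aryl iminium chloride 2 (not isolated)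
Conditions: POCl3, DMF, 0 °C → rt; then ice-water, 50 °C
Reagents that add atoms: N,N-dimethylformamide, CN(C)C=O; water, O
Why: Vilsmeier–Haack formylation of a 5-alkylresorcinol should occur para to one hydroxyl and ortho to the other, as established for orcinol and olivetol, and the iminium salt is hydrolysed to the aldehyde on aqueous work-up.

**Step 2**
Reactants: 3 2,4-dihydroxy-6-propylbenzaldehyde
Product: 4 2-hydroxy-4-methoxy-6-propylbenzaldehyde
Conditions: MeI (1.05 equiv), K2CO3 (1.0 equiv), acetone, rt
Reagents that add atoms: iodomethane, CI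
Why: Williamson etherification with one equivalent of electrophile should select the more acidic, unchelated C4 hydroxyl, because the C2 hydroxyl is held in a hydrogen bond to the aldehyde.

**Step 3**
Reactants: 4 2-hydroxy-4-methoxy-6-propylbenzaldehyde
Product: 5 2-(benzyloxy)-4-methoxy-6-propylbenzaldehyde
Conditions: BnBr, K2CO3, DMF, 60 °C
Reagents that add atoms: benzyl bromide, BrCc1ccccc1
Why: Williamson etherification under more forcing conditions should alkylate the remaining chelated phenol, the only acidic site left.

**Step 4**
Reactants: 5 2-(benzyloxy)-4-methoxy-6-propylbenzaldehyde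
Product: 6 2-(benzyloxy)-4-methoxy-6-propylbenzoic acid
Conditions: NaClO2, NaH2PO4, 2-methyl-2-butene, t-BuOH/H2O, rt
Reagents that add atoms: sodium chlorite, [Na+].[O-]Cl=O
Why: Pinnick oxidation converts the hindered aldehyde into the acid by addition and fragmentation of chlorous acid, while 2-methyl-2-butene traps hypochlorous acid and so protects the electron-rich ring from chlorination.

**Step 5**
Reactants: 7 methyl 2,4-dihydroxy-3,6-dimethylbenzoate (atraric acid)
Product: 8 methyl 2-hydroxy-3,6-dimethyl-4-{[(trifluoromethyl)sulfonyl]oxy}benzoate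
Conditions: Tf2O (1.05 equiv), pyridine, CH2Cl2, −20 → 0 °C
Reagents that add atoms: trifluoromethanesulfonic anhydride, O=S(=O)(OS(=O)(=O)C(F)(F)F)C(F)(F)F
Why: Selective O-sulfonylation should take the free C4' hydroxyl, since the C2' hydroxyl is hydrogen-bonded to the ester carbonyl and flanked by the C3' methyl and the C1' ester.

**Step 6**
Reactants: 8 methyl 2-hydroxy-3,6-dimethyl-4-{[(trifluoromethyl)sulfonyl]oxy}benzoate
Product: 9 methyl 2-(benzyloxy)-3,6-dimethyl-4-{[(trifluoromethyl)sulfonyl]oxy}benzoate
Conditions: BnBr, K2CO3, dry DMF, 40 °C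
Reagents that add atoms: benzyl bromide, BrCc1ccccc1
Why: Williamson etherification of the salicylate-type phenol is standard, and an aryl triflate should tolerate carbonate in dry DMF at moderate temperature.

**Step 7**
Reactants: 9 methyl 2-(benzyloxy)-3,6-dimethyl-4-{[(trifluoromethyl)sulfonyl]oxy}benzoate
Product: 10 methyl 2-(benzyloxy)-3,6-dimethyl-4-(4,4,5,5-tetramethyl-1,3,2-dioxaborolan-2-yl)benzoate
Conditions: B2pin2, PdCl2(dppf) (5 mol %), KOAc, 1,4-dioxane, 90 °C
Reagents that add atoms: bis(pinacolato)diboron, CC1(C)OB(OC1(C)C)B1OC(C)(C)C(C)(C)O1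
Why: Miyaura borylation (oxidative addition of zerovalent palladium into the C–OTf bond, acetate-assisted transmetalation from the diboron, reductive elimination) is reliable for aryl triflates carrying a single ortho methyl, and the ester and benzyl ether are inert to it.

**Step 8**
Reactants: 10 methyl 2-(benzyloxy)-3,6-dimethyl-4-(4,4,5,5-tetramethyl-1,3,2-dioxaborolan-2-yl)benzoate
Product: 11 [3-(benzyloxy)-4-(methoxycarbonyl)-2,5-dimethylphenyl]boronic acid
Conditions: NaIO4, NH4OAc, acetone/H2O, rt
Reagents that add atoms: water, O
Why: Oxidative cleavage of pinacol by periodate drives the hydrolysis equilibrium of the boronate to the free boronic acid under buffered, near-neutral conditions that leave the ester and benzyl ether alone.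

**Step 9**
Reactants: 6 2-(benzyloxy)-4-methoxy-6-propylbenzoic acid; 11 [3-(benzyloxy)-4-(methoxycarbonyl)-2,5-dimethylphenyl]boronic acid (2 equiv)
Product: 12 methyl 2-(benzyloxy)-4-{[2-(benzyloxy)-4-methoxy-6-propylbenzoyl]oxy}-3,6-dimethylbenzoate (O,O'-dibenzyl Peruvinide A)
Conditions: Cu(OTf)2 (40 mol %), urea, 4 Å MS, EtOAc, air, 60 °C
Reagents that add atoms: none
Why: The carboxylate of 6 binds divalent copper, the aryl group of 11 passes from boron to copper, air oxidises the aryl copper carboxylate to the trivalent state, and C–O reductive elimination releases the aryl ester while O2 returns copper to the divalent state. The closest known reaction is the Chan–Lam O-arylation of carboxylic acids with arylboronic acids promoted by Cu(OTf)2. No ring closes and no stereocentre is created, the step forming only the bond between the ester oxygen and C4' of ring B. The congested acyl carbon C1 of ring A is never attacked, since the new bond is made at the carboxylate oxygen, one atom away from the C2 benzyloxy and C6 propyl groups, and the boron-bearing carbon has only the C3' methyl as ortho substituent. Selectivity for the carboxylate oxygen is secured by the benzyl ethers on both phenols and by the non-nucleophilic triflate counter-ion, which offers no competing carboxylate, and the site on ring B is fixed ipso to boron. The excess of 11 and the molecular sieves should offset protodeboronation and oxidative hydroxylation of the boronic acid.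

**Step 10**
Reactants: 12 methyl 2-(benzyloxy)-4-{[2-(benzyloxy)-4-methoxy-6-propylbenzoyl]oxy}-3,6-dimethylbenzoate
Product: 13 Peruvinide A, methyl 2-hydroxy-4-[(2-hydroxy-4-methoxy-6-propylbenzoyl)oxy]-3,6-dimethylbenzoate
Conditions: H2 (1 atm), 10% Pd/C, EtOAc, rt
Reagents that add atoms: none
Why: Hydrogenolysis of the two benzyl aryl ethers over Pd/C should free both chelated phenols, while the aryl ester, methyl ester and aromatic rings stay untouched in a non-nucleophilic solvent.

**Compound list**
1 | 5-propylresorcinol (5-propylbenzene-1,3-diol) | CCCc1cc(O)cc(O)c1 | starting material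
2 | [(2,4-dihydroxy-6-propylphenyl)methylidene]dimethyliminium chloride | CCCc1cc(O)cc(O)c1C=[N+](C)C.[Cl-] | intermediate
3 | 2,4-dihydroxy-6-propylbenzaldehyde | CCCc1cc(O)cc(O)c1C=O | intermediate
4 | 2-hydroxy-4-methoxy-6-propylbenzaldehyde | CCCc1cc(OC)cc(O)c1C=O | intermediate
5 | 2-(benzyloxy)-4-methoxy-6-propylbenzaldehyde | CCCc1cc(OC)cc(OCc2ccccc2)c1C=O | intermediate
6 | 2-(benzyloxy)-4-methoxy-6-propylbenzoic acid | CCCc1cc(OC)cc(OCc2ccccc2)c1C(=O)O | intermediate
7 | methyl 2,4-dihydroxy-3,6-dimethylbenzoate (atraric acid) | COC(=O)c1c(C)cc(O)c(C)c1O | starting material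
8 | methyl 2-hydroxy-3,6-dimethyl-4-{[(trifluoromethyl)sulfonyl]oxy}benzoate | COC(=O)c1c(C)cc(OS(=O)(=O)C(F)(F)F)c(C)c1O | intermediate
9 | methyl 2-(benzyloxy)-3,6-dimethyl-4-{[(trifluoromethyl)sulfonyl]oxy}benzoate | COC(=O)c1c(C)cc(OS(=O)(=O)C(F)(F)F)c(C)c1OCc1ccccc1 | intermediate
10 | methyl 2-(benzyloxy)-3,6-dimethyl-4-(4,4,5,5-tetramethyl-1,3,2-dioxaborolan-2-yl)benzoate | COC(=O)c1c(C)cc(B2OC(C)(C)C(C)(C)O2)c(C)c1OCc1ccccc1 | intermediate
11 | [3-(benzyloxy)-4-(methoxycarbonyl)-2,5-dimethylphenyl]boronic acid | COC(=O)c1c(C)cc(B(O)O)c(C)c1OCc1ccccc1 | intermediate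
12 | methyl 2-(benzyloxy)-4-{[2-(benzyloxy)-4-methoxy-6-propylbenzoyl]oxy}-3,6-dimethylbenzoate | CCCc1cc(OC)cc(OCc2ccccc2)c1C(=O)Oc1cc(C)c(C(=O)OC)c(OCc2ccccc2)c1C | intermediate
13 | Peruvinide A | CCCc1cc(OC)cc(O)c1C(=O)Oc1cc(C)c(C(=O)OC)c(O)c1C | target

**Count**
Total steps: 10. Longest linear sequence: 6 steps (four steps to either fragment, then steps 9 and 10).

**Steps most likely to fail**

Step 9. The risk is slow transfer of the ortho-methyl, ester-deactivated aryl group from boron to copper, with protodeboronation or oxidation to the phenol consuming the boronic acid before the hindered carboxylate is arylated. The fallback forms the ester bond at the acyl carbon instead. Setting out from acid 6 and atraric acid 7, trifluoroacetic anhydride in toluene at room temperature should convert 6 into 2-(benzyloxy)-4-methoxy-6-propylbenzoic trifluoroacetic anhydride F1. This acylates the free C4' hydroxyl of 7, the C2' hydroxyl being chelated to the ester, to give methyl 4-{[2-(benzyloxy)-4-methoxy-6-propylbenzoyl]oxy}-2-hydroxy-3,6-dimethylbenzoate F2. Hydrogenolysis of its single benzyl ether (H2, Pd/C, EtOAc) returns to the route at 13.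

Step 6. The risk is loss of the triflate by sulfonyl transfer or hydrolysis under the basic alkylation conditions, together with sluggish alkylation of the chelated, doubly flanked phenol. The fallback changes the order so that no triflate is present during the alkylation. Setting out from 8, Miyaura borylation (B2pin2, PdCl2(dppf), KOAc, dioxane, 90 °C) should tolerate the free phenol and give methyl 2-hydroxy-3,6-dimethyl-4-(4,4,5,5-tetramethyl-1,3,2-dioxaborolan-2-yl)benzoate F3. Benzylation of F3 (BnBr, K2CO3, DMF) rejoins the route at 10.

Step 8. The risk is incomplete cleavage of the pinacol ester, or protodeboronation of the liberated boronic acid during prolonged exposure to aqueous periodate. The fallback passes through a trifluoroborate. Setting out from 10, KHF2 in MeOH/H2O should give potassium [3-(benzyloxy)-4-(methoxycarbonyl)-2,5-dimethylphenyl]trifluoroborate F4, a salt that can be freed of pinacol by trituration. Me3SiCl and water in MeCN then release the boronic acid and return to the route at 11.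

**Further compounds**
F1 | step 9 | 2-(benzyloxy)-4-methoxy-6-propylbenzoic trifluoroacetic anhydride | CCCc1cc(OC)cc(OCc2ccccc2)c1C(=O)OC(=O)C(F)(F)F
F2 | step 9 | methyl 4-{[2-(benzyloxy)-4-methoxy-6-propylbenzoyl]oxy}-2-hydroxy-3,6-dimethylbenzoate | CCCc1cc(OC)cc(OCc2ccccc2)c1C(=O)Oc1cc(C)c(C(=O)OC)c(O)c1C
F3 | step 6 | methyl 2-hydroxy-3,6-dimethyl-4-(4,4,5,5-tetramethyl-1,3,2-dioxaborolan-2-yl)benzoate | COC(=O)c1c(C)cc(B2OC(C)(C)C(C)(C)O2)c(C)c1O
F4 | step 8 | potassium [3-(benzyloxy)-4-(methoxycarbonyl)-2,5-dimethylphenyl]trifluoroborate | COC(=O)c1c(C)cc([B-](F)(F)F)c(C)c1OCc1ccccc1.[K+]
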